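**Plan**
- Retrosynthesis: the C3 methyl ester and the C2 CH2OH are both traced back to N-acyl oxazolidinones. The carbocycle is then cut at C2–C3 and at C1–C8a, which leaves two molecules of one N-sinapoyl imide.
- Enabling feature: the target is two 4-hydroxy-3,5-dimethoxyphenyl–C3 units joined side-chain carbon to side-chain carbon (C2–C3, like polarity) and C1–C8a. Each OH is para to its side chain (C7–OH para to C4a; the pendant OH para to C1), so each unit can pass through a phenoxyl radical and a p-quinone methide. The OMe groups block both positions ortho to OH and activate C8a (para to the C6–OMe).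
- Forward: monomer 7 in three steps (N-acylation, ylide, Wittig). Oxidative dehydrodimerization then forms C2–C3 and closes the ring C1–C2–C3–C4–C4a–C8a in one operation. LiBH4 and then methanolysis differentiate the two acyl groups.
- Stereochemistry: C2 comes from the auxiliary-controlled face of the radical coupling; C1 comes from trans-selective closure onto the quinone methide (1,2-induction).

Key step: step 4

Remarks on the chemistry: the numbering of the 1-aryl-1,2-dihydronaphthalene (C1 aryl, C2 CH2OH, C3 ester) is kept for all bicyclic compounds, and C7/C8/C9 denote the cinnamoyl side chain (C8 α to C=O). Assumption: the radical coupling follows the chelated s-cis, syn-carbonyl model of N-enoyl oxazolidinones (bond formation at C8 anti to the 4-benzyl group). The enantiomer of auxiliary 1 used is the one that leads to the (1S,2R) series.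

Step 1
Reactants: 1 4-benzyloxazolidin-2-one, its enantiomer chosen for (1S,2R)-11 in step 4; 2 bromoacetyl bromide
Product: 3 4-benzyl-3-(2-bromoacetyl)oxazolidin-2-one
Conditions: n-BuLi, THF, −78 °C; then 2, −78 → 0 °C
Reagents that add atoms: none
Why: N-acylation of the lithiated oxazolidinone occurs at the acyl bromide, which is far more electrophilic than the alkyl bromide, and leaves the auxiliary stereocentre untouched.

Step 2
Reactants: 3 4-benzyl-3-(2-bromoacetyl)oxazolidin-2-one
Product: 5 4-benzyl-3-[2-(triphenyl-λ5-phosphanylidene)acetyl]oxazolidin-2-one, via phosphonium bromide 4 (not isolated)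
Conditions: PPh3, toluene, rt; then Et3N, CH2Cl2, 0 °C
Reagents that add atoms: triphenylphosphine, c1ccc(cc1)P(c1ccccc1)c1ccccc1
Why: SN2 displacement of the α-bromide by PPh3 gives a phosphonium salt whose CH2, flanked by P+ and the imide carbonyl, is acidic enough for Et3N to give the stabilized ylide (standard phosphorane preparation).

Step 3
Reactants: 5 4-benzyl-3-[2-(triphenyl-λ5-phosphanylidene)acetyl]oxazolidin-2-one; 6 syringaldehyde (4-hydroxy-3,5-dimethoxybenzaldehyde)
Product: 7 4-benzyl-3-[(E)-3-(4-hydroxy-3,5-dimethoxyphenyl)acryloyl]oxazolidin-2-one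
Conditions: toluene, 80 °C
Reagents that add atoms: none
Why: The Wittig reaction of a carbonyl-stabilized ylide is E-selective and tolerates the free phenol of p-hydroxybenzaldehydes, so no protecting group is needed.

Step 4
Reactants: 7 4-benzyl-3-[(E)-3-(4-hydroxy-3,5-dimethoxyphenyl)acryloyl]oxazolidin-2-one (two molecules)
Product: 11 3,3′-{[(1S,2R)-7-hydroxy-1-(4-hydroxy-3,5-dimethoxyphenyl)-6,8-dimethoxy-1,2-dihydronaphthalene-2,3-diyl]dicarbonyl}bis(4-benzyloxazolidin-2-one), via phenoxyl radical 8 (not isolated), via bis-quinone methide 9 (not isolated), via mono-quinone methide 10 (not isolated)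
Conditions: FeCl3 (anhydrous, 2.2 equiv), acetone, −20 → 0 °C; aq. Rochelle salt work-up
Reagents that add atoms: none
Why: Fe(III) oxidizes the 2,6-dimethoxyphenol of 7 to phenoxyl radical 8, whose spin is delocalized to C8; two radicals join C8–C8′ (two carbons of like polarity) to give bis-quinone methide 9, one half of which rearomatizes by loss of its C8–H to the (E)-cinnamoyl unit of 10, and the ring carbon of that half ortho to the side chain and para to OMe then attacks the remaining quinone methide carbon C7′. The closest known reaction type is the biomimetic FeCl3 dehydrodimerization of sinapate esters to thomasidioates, together with its chiral-auxiliary variants on hydroxycinnamoyl amides and imides. The carbocycle closes in a 6-exo-trig Friedel–Crafts (vinylogous Michael) mode at the quinone methide carbon, with the arene π bond endo. C2 is set in the radical coupling: iron chelation of the two imide carbonyls should hold the s-cis, syn-carbonyl conformer, so that the 4-benzyl group shields one face of C8 and both halves bond anti to it (matched, C2-symmetric 9); this centre survives because only one half tautomerizes. C1 is set in the closure, where the aryl group should enter trans to the C2 acyl group (1,2-induction, pseudo-diaxial arrangement away from the peri C8–OMe). The step needs 8–8′ coupling over 8–O–4 or ring coupling, which the OMe groups at both positions ortho to OH secure, and closure faster than over-oxidation or a second tautomerization, which low temperature, about one oxidant equivalent per phenol and Lewis-acid activation of the quinone methide should favour.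

Step 5
Reactants: 11 bis-imide dimer (name as in step 4)
Product: 12 4-benzyl-3-{[(1S,2R)-7-hydroxy-1-(4-hydroxy-3,5-dimethoxyphenyl)-2-(hydroxymethyl)-6,8-dimethoxy-1,2-dihydronaphthalen-3-yl]carbonyl}oxazolidin-2-one
Conditions: LiBH4 (excess), MeOH (1 equiv), THF, 0 °C; aq. NH4Cl
Reagents that add atoms: none
Why: Reductive exocyclic cleavage of an N-acyl oxazolidinone by LiBH4 should occur only at the saturated C2 imide, because the C3 imide is a p-hydroxycinnamoyl unit that the ring-A phenolate turns into a poorly electrophilic vinylogous carbamate; neither stereocentre is touched.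

Step 6
Reactants: 12 hydroxy imide (name as in step 5)
Product: 13 methyl (1S,2R)-7-hydroxy-1-(4-hydroxy-3,5-dimethoxyphenyl)-2-(hydroxymethyl)-6,8-dimethoxy-1,2-dihydronaphthalene-3-carboxylate (target)
Conditions: MeMgBr, MeOH, 0 °C → rt; aq. NH4Cl
Reagents that add atoms: methanol, CO
Why: Methoxymagnesium bromide formed in the flask transesterifies the N-acyl oxazolidinone at the exocyclic carbonyl, which Mg(II) activates by chelation between the two imide carbonyls, and the hydroxy ester should not lactonize because the trans pseudo-diaxial C1-aryl/C2-CH2OH pair keeps the CH2OH out of the plane of the C3 ester; no stereocentre is touched.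

**Compound list**
1 | 4-benzyloxazolidin-2-one (one enantiomer; hand of the auxiliary not drawn here or in 3–5 and 7–12) | O=C1NC(Cc2ccccc2)CO1 | starting material
2 | bromoacetyl bromide | BrCC(Br)=O | starting material
3 | 4-benzyl-3-(2-bromoacetyl)oxazolidin-2-one | O=C(CBr)N1C(=O)OCC1Cc1ccccc1 | intermediate
4 | [2-(4-benzyl-2-oxooxazolidin-3-yl)-2-oxoethyl]triphenylphosphonium bromide | O=C(C[P+](c1ccccc1)(c1ccccc1)c1ccccc1)N1C(=O)OCC1Cc1ccccc1.[Br-] | intermediate
5 | 4-benzyl-3-[2-(triphenyl-λ5-phosphanylidene)acetyl]oxazolidin-2-one | O=C(C=P(c1ccccc1)(c1ccccc1)c1ccccc1)N1C(=O)OCC1Cc1ccccc1 | intermediate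
6 | syringaldehyde (4-hydroxy-3,5-dimethoxybenzaldehyde) | COc1cc(C=O)cc(OC)c1O | starting material
7 | 4-benzyl-3-[(E)-3-(4-hydroxy-3,5-dimethoxyphenyl)acryloyl]oxazolidin-2-one | COc1cc(/C=C/C(=O)N2C(=O)OCC2Cc2ccccc2)cc(OC)c1O | intermediate
8 | phenoxyl radical of 7 (spin delocalized to C8) | COc1cc(/C=C/C(=O)N2C(=O)OCC2Cc2ccccc2)cc(OC)c1[O] | intermediate
9 | (2R,3R)-1,4-bis(4-benzyl-2-oxooxazolidin-3-yl)-2,3-bis[(3,5-dimethoxy-4-oxocyclohexa-2,5-dien-1-ylidene)methyl]butane-1,4-dione (8–8′ bis-quinone methide) | O=C1C(OC)=CC(=C[C@@H](C(=O)N2C(=O)OCC2Cc2ccccc2)[C@H](C(=O)N2C(=O)OCC2Cc2ccccc2)C=C2C=C(OC)C(=O)C(OC)=C2)C=C1OC | intermediate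
10 | (2E,3R)-1,4-bis(4-benzyl-2-oxooxazolidin-3-yl)-3-[(3,5-dimethoxy-4-oxocyclohexa-2,5-dien-1-ylidene)methyl]-2-(4-hydroxy-3,5-dimethoxybenzylidene)butane-1,4-dione (mono-quinone methide) | COc1cc(/C=C(/C(=O)N2C(=O)OCC2Cc2ccccc2)[C@H](C(=O)N2C(=O)OCC2Cc2ccccc2)C=C2C=C(OC)C(=O)C(OC)=C2)cc(OC)c1O | intermediate
11 | 3,3′-{[(1S,2R)-7-hydroxy-1-(4-hydroxy-3,5-dimethoxyphenyl)-6,8-dimethoxy-1,2-dihydronaphthalene-2,3-diyl]dicarbonyl}bis(4-benzyloxazolidin-2-one) | O=C(C1=Cc2cc(OC)c(O)c(OC)c2[C@H](c2cc(OC)c(O)c(OC)c2)[C@H]1C(=O)N1C(=O)OCC1Cc1ccccc1)N1C(=O)OCC1Cc1ccccc1 | intermediate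
12 | 4-benzyl-3-{[(1S,2R)-7-hydroxy-1-(4-hydroxy-3,5-dimethoxyphenyl)-2-(hydroxymethyl)-6,8-dimethoxy-1,2-dihydronaphthalen-3-yl]carbonyl}oxazolidin-2-one | O=C(C1=Cc2cc(OC)c(O)c(OC)c2[C@H](c2cc(OC)c(O)c(OC)c2)[C@H]1CO)N1C(=O)OCC1Cc1ccccc1 | intermediate
13 | methyl (1S,2R)-7-hydroxy-1-(4-hydroxy-3,5-dimethoxyphenyl)-2-(hydroxymethyl)-6,8-dimethoxy-1,2-dihydronaphthalene-3-carboxylate | COC(=O)C1=Cc2cc(OC)c(O)c(OC)c2[C@H](c2cc(OC)c(O)c(OC)c2)[C@H]1CO | target

**Step count and risks**
Total steps: 6. Longest linear sequence: 6 (1 → 3 → 5 → 7 → 11 → 12 → 13).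

Steps most likely to fail:

Step 4. The facial discrimination in the radical coupling may be incomplete, which would erode the enantiomeric purity through unlike pairing. In addition, 8–O–4 coupling, over-oxidation of the product phenols, or tautomerization of both halves before ring closure may lower the yield. The fallback sets out from 6 (with the (S)-auxiliary F9) and returns to the route at 13. Compound 6 is protected (MOMCl, i-Pr2NEt, CH2Cl2) as 3,5-dimethoxy-4-(methoxymethoxy)benzaldehyde F1. Stobbe condensation of F1 with dimethyl succinate (NaOMe, MeOH, reflux) should give (E)-4-[3,5-dimethoxy-4-(methoxymethoxy)phenyl]-3-(methoxycarbonyl)but-3-enoic acid F2. The acid is joined to F9 (PivCl, Et3N, THF; then F9, LiCl) to give the imide methyl (E)-2-{2-[(S)-4-benzyl-2-oxooxazolidin-3-yl]-2-oxoethyl}-3-[3,5-dimethoxy-4-(methoxymethoxy)phenyl]acrylate F3. An Evans syn-aldol reaction of F3 (Bu2BOTf, i-Pr2NEt, CH2Cl2, −78 → 0 °C) with a second portion of F1 sets the C2 centre through the Zimmerman–Traxler transition state and should give methyl (2E,3S,4S)-3-[(S)-4-benzyl-2-oxooxazolidine-3-carbonyl]-2-[3,5-dimethoxy-4-(methoxymethoxy)benzylidene]-4-[3,5-dimethoxy-4-(methoxymethoxy)phenyl]-4-hydroxybutanoate F4. TFA in CH2Cl2 at 0 °C ionizes the benzylic alcohol, closes the ring by Friedel–Crafts alkylation trans to the acyl group and removes both MOM groups, giving methyl (1S,2R)-2-[(S)-4-benzyl-2-oxooxazolidine-3-carbonyl]-7-hydroxy-1-(4-hydroxy-3,5-dimethoxyphenyl)-6,8-dimethoxy-1,2-dihydronaphthalene-3-carboxylate F5. LiBH4 under the conditions of step 5 then reduces only the C2 imide of F5 and gives 13 directly, since the C3 carbonyl is already the methyl ester.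

Step 5. The hydride may fail to discriminate between the two imides (over-reduction or conjugate reduction at C3), or the new alkoxide may transfer the C3 acyl group intramolecularly. The fallback sets out from 11 and returns at 13. Both imides are methanolysed (NaOMe, MeOH, 0 °C → rt) to dimethyl (1S,2R)-7-hydroxy-1-(4-hydroxy-3,5-dimethoxyphenyl)-6,8-dimethoxy-1,2-dihydronaphthalene-2,3-dicarboxylate F6. LiOH (THF/H2O, 0 °C) should hydrolyse the non-conjugated C2 ester faster than the phenolate-deactivated C3 cinnamate ester and give (1S,2R)-7-hydroxy-1-(4-hydroxy-3,5-dimethoxyphenyl)-6,8-dimethoxy-3-(methoxycarbonyl)-1,2-dihydronaphthalene-2-carboxylic acid F7. BH3·SMe2 (THF, 0 °C) reduces the carboxylic acid in the presence of the conjugated ester and gives 13.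

Step 6. Methoxide may open the oxazolidinone ring (endocyclic attack), or methanolysis of the hindered, phenolate-deactivated enoyl imide may be too slow. The fallback sets out from 12 and returns at 13. Hydrolysis with LiOH/H2O2 (THF/H2O, 0 °C), which is strongly exocyclic-selective, should give (1S,2R)-7-hydroxy-1-(4-hydroxy-3,5-dimethoxyphenyl)-2-(hydroxymethyl)-6,8-dimethoxy-1,2-dihydronaphthalene-3-carboxylic acid F8. Esterification of F8 with TMSCHN2 (MeOH/toluene, 0 °C, one equivalent) should methylate the carboxylic acid only and give 13.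

**Further compounds**
F1 | step 4 | 3,5-dimethoxy-4-(methoxymethoxy)benzaldehyde | COCOc1c(OC)cc(C=O)cc1OC
F2 | step 4 | (E)-4-[3,5-dimethoxy-4-(methoxymethoxy)phenyl]-3-(methoxycarbonyl)but-3-enoic acid | COCOc1c(OC)cc(/C=C(\CC(=O)O)C(=O)OC)cc1OC
F3 | step 4 | methyl (E)-2-{2-[(S)-4-benzyl-2-oxooxazolidin-3-yl]-2-oxoethyl}-3-[3,5-dimethoxy-4-(methoxymethoxy)phenyl]acrylate | COCOc1c(OC)cc(/C=C(\CC(=O)N2C(=O)OC[C@@H]2Cc2ccccc2)C(=O)OC)cc1OC
F4 | step 4 | methyl (2E,3S,4S)-3-[(S)-4-benzyl-2-oxooxazolidine-3-carbonyl]-2-[3,5-dimethoxy-4-(methoxymethoxy)benzylidene]-4-[3,5-dimethoxy-4-(methoxymethoxy)phenyl]-4-hydroxybutanoate | COCOc1c(OC)cc(/C=C(/C(=O)OC)[C@H](C(=O)N2C(=O)OC[C@@H]2Cc2ccccc2)[C@H](O)c2cc(OC)c(OCOC)c(OC)c2)cc1OC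
F5 | step 4 | methyl (1S,2R)-2-[(S)-4-benzyl-2-oxooxazolidine-3-carbonyl]-7-hydroxy-1-(4-hydroxy-3,5-dimethoxyphenyl)-6,8-dimethoxy-1,2-dihydronaphthalene-3-carboxylate | COC(=O)C1=Cc2cc(OC)c(O)c(OC)c2[C@H](c2cc(OC)c(O)c(OC)c2)[C@H]1C(=O)N1C(=O)OC[C@@H]1Cc1ccccc1
F6 | step 5 | dimethyl (1S,2R)-7-hydroxy-1-(4-hydroxy-3,5-dimethoxyphenyl)-6,8-dimethoxy-1,2-dihydronaphthalene-2,3-dicarboxylate | COC(=O)C1=Cc2cc(OC)c(O)c(OC)c2[C@H](c2cc(OC)c(O)c(OC)c2)[C@H]1C(=O)OC
F7 | step 5 | (1S,2R)-7-hydroxy-1-(4-hydroxy-3,5-dimethoxyphenyl)-6,8-dimethoxy-3-(methoxycarbonyl)-1,2-dihydronaphthalene-2-carboxylic acid | COC(=O)C1=Cc2cc(OC)c(O)c(OC)c2[C@H](c2cc(OC)c(O)c(OC)c2)[C@H]1C(=O)O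
F8 | step 6 | (1S,2R)-7-hydroxy-1-(4-hydroxy-3,5-dimethoxyphenyl)-2-(hydroxymethyl)-6,8-dimethoxy-1,2-dihydronaphthalene-3-carboxylic acid | OC(=O)C1=Cc2cc(OC)c(O)c(OC)c2[C@H](c2cc(OC)c(O)c(OC)c2)[C@H]1CO
F9 | step 4 | (S)-4-benzyloxazolidin-2-one | O=C1N[C@@H](Cc2ccccc2)CO1
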